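## Retrosynthetic overview

1. Target ⇒ β-hydroxy ketone at C1: the C1 carbinol is set last by a 1,3-syn boron-chelate reduction directed by the C3 hydroxyl.
2. β-Hydroxy ketone ⇒ acetonide-protected keto formate: the O5 formate is exchanged for 14-methylpentadecanoate, then the acetonide is removed.
3. Keto formate ⇒ C1–C2 bond by a blue-light, nickel-catalysed ring-opening acylation of an anomeric N-alkoxyphthalimide of 2-deoxy-L-fucose with the bis-oxazole carboxylic acid. Sugar C1 leaves as the O5 formate; C3, C4, C5 and the C6 methyl come unchanged from 3,4-di-O-acetyl-L-fucal.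
4. Bis-oxazole acid ⇒ Negishi union of two bought oxazoles, then saponification.
5. Ring order: neither oxazole is built (both bought, joined first). A temporary dioxolane is closed on the glycal, the pyranose is opened in the key step, and the dioxolane is removed before the final reduction.

Assumption: 5-(chloromethyl)-1,3-oxazole, ethyl 2-chloro-1,3-oxazole-4-carboxylate, 3,4-di-O-acetyl-L-fucal (made in bulk from L-fucose; the only chiral material) and 14-methylpentadecanoic acid are catalogue compounds.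

Notation: BisOx = 2-(1,3-oxazol-5-ylmethyl)-1,3-oxazol-4-yl. Open-chain compounds are numbered C1 (carbon next to BisOx) to C6 (methyl), as in the target; pyranoid compounds use sugar numbering.

## Route

Step 1
Reactants: 1 5-(chloromethyl)-1,3-oxazole; 2 ethyl 2-chloro-1,3-oxazole-4-carboxylate
Product: 4 ethyl 2-(1,3-oxazol-5-ylmethyl)-1,3-oxazole-4-carboxylate, via (1,3-oxazol-5-ylmethyl)zinc chloride 3 (not isolated)
Conditions: 1, Zn dust, LiCl, THF, 25 °C; then 2, Pd(PPh3)4 (3 mol%), THF, 50 °C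
Reagents that add atoms: none
Why: LiCl-assisted zinc insertion into the hetero-benzylic C–Cl bond followed by Negishi cross-coupling at the activated 2-chloro position of the oxazole ester joins the two bought rings; no stereocentre is involved.

Step 2
Reactants: 4 ethyl 2-(1,3-oxazol-5-ylmethyl)-1,3-oxazole-4-carboxylate
Product: 5 2-(1,3-oxazol-5-ylmethyl)-1,3-oxazole-4-carboxylic acid
Conditions: LiOH·H2O, THF/H2O 3:1, 0 to 20 °C; then 1 M HCl to pH 3
Reagents that add atoms: lithium hydroxide, [Li+].[OH-]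
Why: Ester saponification; both oxazoles tolerate cold aqueous hydroxide.

Step 3
Reactants: 6 3,4-di-O-acetyl-L-fucal
Product: 7 L-fucal (1,5-anhydro-2,6-dideoxy-L-lyxo-hex-1-enitol)
Conditions: K2CO3 (0.1 equiv), MeOH, 20 °C
Reagents that add atoms: none
Why: Base-catalysed transesterification (Zemplén-type deacetylation) frees the 3,4-diol without touching C3, C4 or C5.

Step 4
Reactants: 7 L-fucal
Product: 8 3,4-O-isopropylidene-L-fucal
Conditions: 2,2-dimethoxypropane, PPTS (5 mol%), acetone, 0 to 20 °C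
Reagents that add atoms: 2,2-dimethoxypropane, COC(C)(C)OC
Why: Acid-catalysed transketalisation onto the cis-3,4-diol of the galacto-configured glycal gives the cis-fused dioxolane, and PPTS is mild enough to leave the enol ether intact.

Step 5
Reactants: 8 3,4-O-isopropylidene-L-fucal
Product: 9 2-[(2,6-dideoxy-3,4-O-isopropylidene-α-L-lyxo-hexopyranosyl)oxy]isoindoline-1,3-dione
Conditions: N-hydroxyphthalimide (1.2 equiv), PPh3·HBr (5 mol%), CH2Cl2, 20 °C
Reagents that add atoms: N-hydroxyphthalimide, O=C1c2ccccc2C(=O)N1O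
Why: Acid-catalysed hydroalkoxylation of the glycal (Falck–Mioskowski-type 2-deoxyglycosylation) protonates C2 and traps the oxocarbenium ion axially with the N–OH group; the new anomeric centre (α) is destroyed in step 6.

Step 6
Reactants: 9 2-[(2,6-dideoxy-3,4-O-isopropylidene-α-L-lyxo-hexopyranosyl)oxy]isoindoline-1,3-dione; 5 2-(1,3-oxazol-5-ylmethyl)-1,3-oxazole-4-carboxylic acid
Product: 11 (3S,4R,5S)-1-(BisOx)-5-formyloxy-3,4-(isopropylidenedioxy)hexan-1-one, via mixed tert-butyl carbonic anhydride 10 (not isolated)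
Conditions: 5 (1.5 equiv), Boc2O (1.6 equiv), MgCl2 (1.5 equiv), 2,6-lutidine, DMA, 25 °C, 30 min; then 9, NiBr2(dme) (10 mol%), 4,4′-di-tert-butyl-2,2′-bipyridine (12 mol%), [Ir(ppy)2(dtbbpy)]PF6 (1 mol%), Hantzsch ester (1.5 equiv), 450 nm LEDs, degassed DMA, 25 °C
Reagents that add atoms: none
Why: Proposed new method: the reduced iridium photocatalyst (Hantzsch ester as terminal reductant) cleaves the N–O bond of 9 to the anomeric alkoxy radical, whose β-scission of C1–C2 (driven by formate C=O formation) opens the pyranose, leaves sugar C1 as the O5 formate and releases the primary C2 radical; this radical is captured by the divalent acylnickel species formed from zerovalent nickel and anhydride 10, and reductive elimination from trivalent nickel forges the C1–C2 ketone bond without touching C3, C4 or C5. The closest known reactions are the Suárez anomeric alkoxy-radical fragmentation of sugar lactols, photoreductive β-scission of N-alkoxyphthalimides, and nickel-catalysed reductive acylation of alkyl radicals with carboxylic acids activated in situ.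

Step 7
Reactants: 11 (3S,4R,5S)-1-(BisOx)-5-formyloxy-3,4-(isopropylidenedioxy)hexan-1-one
Product: 12 (3S,4R,5S)-1-(BisOx)-5-hydroxy-3,4-(isopropylidenedioxy)hexan-1-one (in equilibrium with its six-membered cyclic hemiketal)
Conditions: K2CO3 (0.2 equiv), MeOH, −10 °C, 15 min
Reagents that add atoms: none
Why: Formate esters undergo transesterification far faster than the β-alkoxy ketone or the acetonide can react, so catalytic carbonate in cold methanol frees O5 only.

Step 8
Reactants: 12 (3S,4R,5S)-1-(BisOx)-5-hydroxy-3,4-(isopropylidenedioxy)hexan-1-one; 13 14-methylpentadecanoic acid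
Product: 14 (3S,4R,5S)-1-(BisOx)-3,4-(isopropylidenedioxy)-5-(14-methylpentadecanoyloxy)hexan-1-one
Conditions: DIC, DMAP, CH2Cl2, 0 to 20 °C
Reagents that add atoms: none
Why: Steglich esterification: the open δ-hydroxy ketone and its hemiketal interconvert, only the secondary C5 hydroxyl of the open form is acylated (the tertiary hemiketal hydroxyl is not), so the equilibrium drains to the open-chain ester with the C5–O bond untouched.

Step 9
Reactants: 14 (3S,4R,5S)-1-(BisOx)-3,4-(isopropylidenedioxy)-5-(14-methylpentadecanoyloxy)hexan-1-one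
Product: 15 (3S,4S,5S)-1-(BisOx)-3,4-dihydroxy-5-(14-methylpentadecanoyloxy)hexan-1-one
Conditions: TFA/H2O 9:1, 0 °C, 30 min
Reagents that add atoms: none
Why: Acid hydrolysis of the isopropylidene acetal; the ester and the oxazoles survive brief cold aqueous TFA, and no stereocentre is involved.

Step 10
Reactants: 15 (3S,4S,5S)-1-(BisOx)-3,4-dihydroxy-5-(14-methylpentadecanoyloxy)hexan-1-one
Product: 17 (1R,3S,4S,5S)-1-(BisOx)-1,3,4-trihydroxyhexan-5-yl 14-methylpentadecanoate (CNP0327583.1), via 3,4-bis-O-(diethylboryl) chelate 16 (not isolated)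
Conditions: Et2BOMe (2.2 equiv), THF/MeOH 4:1, −78 °C; NaBH4 (1.2 equiv), −78 °C; AcOH, then MeOH co-evaporation
Reagents that add atoms: none
Why: Narasaka–Prasad reduction: the boron on O3 chelates the ketone oxygen into a half-chair and external hydride attacks axially, giving the 1,3-syn diol, so (1R) is set by the bought C3 centre.

## Compound list

1 | 5-(chloromethyl)-1,3-oxazole | ClCc1cnco1 | starting material
2 | ethyl 2-chloro-1,3-oxazole-4-carboxylate | CCOC(=O)c1coc(Cl)n1 | starting material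
3 | (1,3-oxazol-5-ylmethyl)zinc chloride | Cl[Zn]Cc1cnco1 | intermediate
4 | ethyl 2-(1,3-oxazol-5-ylmethyl)-1,3-oxazole-4-carboxylate | CCOC(=O)c1coc(Cc2cnco2)n1 | intermediate
5 | 2-(1,3-oxazol-5-ylmethyl)-1,3-oxazole-4-carboxylic acid | OC(=O)c1coc(Cc2cnco2)n1 | intermediate
6 | 3,4-di-O-acetyl-L-fucal (3,4-di-O-acetyl-1,5-anhydro-2,6-dideoxy-L-lyxo-hex-1-enitol) | C[C@@H]1OC=C[C@H](OC(C)=O)[C@@H]1OC(C)=O | starting material
7 | L-fucal (1,5-anhydro-2,6-dideoxy-L-lyxo-hex-1-enitol) | C[C@@H]1OC=C[C@H](O)[C@@H]1O | intermediate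
8 | 3,4-O-isopropylidene-L-fucal | C[C@@H]1OC=C[C@@H]2OC(C)(C)O[C@H]12 | intermediate
9 | 2-[(2,6-dideoxy-3,4-O-isopropylidene-α-L-lyxo-hexopyranosyl)oxy]isoindoline-1,3-dione | C[C@@H]1O[C@@H](ON3C(=O)c4ccccc4C3=O)C[C@@H]2OC(C)(C)O[C@H]12 | intermediate
10 | tert-butyl carbonic 2-(1,3-oxazol-5-ylmethyl)-1,3-oxazole-4-carboxylic anhydride | CC(C)(C)OC(=O)OC(=O)c1coc(Cc2cnco2)n1 | intermediate
11 | (3S,4R,5S)-1-(BisOx)-5-formyloxy-3,4-(isopropylidenedioxy)hexan-1-one | O=CO[C@@H](C)[C@H]1OC(C)(C)O[C@H]1CC(=O)c2coc(Cc3cnco3)n2 | intermediate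
12 | (3S,4R,5S)-1-(BisOx)-5-hydroxy-3,4-(isopropylidenedioxy)hexan-1-one | O[C@@H](C)[C@H]1OC(C)(C)O[C@H]1CC(=O)c2coc(Cc3cnco3)n2 | intermediate
13 | 14-methylpentadecanoic acid | CC(C)CCCCCCCCCCCCC(=O)O | starting material
14 | (3S,4R,5S)-1-(BisOx)-3,4-(isopropylidenedioxy)-5-(14-methylpentadecanoyloxy)hexan-1-one | CC(C)CCCCCCCCCCCCC(=O)O[C@@H](C)[C@H]1OC(C)(C)O[C@H]1CC(=O)c2coc(Cc3cnco3)n2 | intermediate
15 | (3S,4S,5S)-1-(BisOx)-3,4-dihydroxy-5-(14-methylpentadecanoyloxy)hexan-1-one | CC(C)CCCCCCCCCCCCC(=O)O[C@@H](C)[C@@H](O)[C@@H](O)CC(=O)c1coc(Cc2cnco2)n1 | intermediate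
16 | 3,4-bis-O-(diethylboryl) derivative of 15 (boron chelate) | CC(C)CCCCCCCCCCCCC(=O)O[C@@H](C)[C@@H](OB(CC)CC)[C@@H](OB(CC)CC)CC(=O)c1coc(Cc2cnco2)n1 | intermediate
17 | (1R,3S,4S,5S)-1-(BisOx)-1,3,4-trihydroxyhexan-5-yl 14-methylpentadecanoate | CC(C)CCCCCCCCCCCCC(=O)O[C@@H](C)[C@@H](O)[C@@H](O)C[C@@H](O)c1coc(Cc2cnco2)n1 | target

## Step count and risks

Total step count: 10. Longest linear sequence: 8 steps (steps 3 to 10, from 6 to 17).

The three steps most likely to fail:

**Step 6 (the proposed new method).** The alkoxy radical could be reduced to the lactol by the Hantzsch ester before it fragments, or the C2 radical could be reduced or could dimerise before nickel captures it. The fallback uses known chemistry only, sets out from 8 and comes back at 11. Hydration of the glycal 8 (PPh3·HBr cat., H2O, THF, 20 °C) gives the lactol 2,6-dideoxy-3,4-O-isopropylidene-L-lyxo-hexopyranose F1. Suárez alkoxy-radical fragmentation (PhI(OAc)2, I2, CH2Cl2, visible light, 20 °C) gives the primary iodide (2S,3R,4R)-5-iodo-3,4-(isopropylidenedioxy)pentan-2-yl formate F2. Nickel-catalysed reductive acylation of F2 with acid 5, activated in the flask as anhydride 10 (NiBr2(dme), 4,4′-di-tert-butyl-2,2′-bipyridine, Zn, MgCl2, Boc2O, DMA, 25 °C), then gives 11.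

**Step 8.** If 12 sits almost entirely as the cyclic hemiketal, acylation may be slow or may go to the anomeric oxygen. The fallback masks the ketone first, sets out from 11 and comes back at 14. Silylation (TBSOTf, Et3N, CH2Cl2, 0 °C) gives the enol ether (1Z,3S,4R,5S)-1-(BisOx)-1-(tert-butyldimethylsilyloxy)-3,4-(isopropylidenedioxy)hex-1-en-5-yl formate F3. Ammonia in methanol at 0 °C removes the formate to give the enol ether alcohol (1Z,3S,4R,5S)-1-(BisOx)-1-(tert-butyldimethylsilyloxy)-3,4-(isopropylidenedioxy)hex-1-en-5-ol F4, which cannot form a hemiketal. Steglich esterification with 13 (DIC, DMAP) gives the enol ether ester (1Z,3S,4R,5S)-1-(BisOx)-1-(tert-butyldimethylsilyloxy)-3,4-(isopropylidenedioxy)hex-1-en-5-yl 14-methylpentadecanoate F5. HF·pyridine in THF at 0 °C returns the ketone 14.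

**Step 10.** The free C4 hydroxyl of 15 can tie the ketone up as a five-membered hemiketal or bind boron in competition with the C3 chelate, which would lower rate and selectivity. The fallback reduces before deprotection, sets out from 14 and comes back at 17. Chelation-controlled reduction of the β-alkoxy ketone (Zn(BH4)2, Et2O, −30 °C; zinc bridges the ketone oxygen and the dioxolane O3) gives the 1,3-syn alcohol (1R,3S,4R,5S)-1-(BisOx)-1-hydroxy-3,4-(isopropylidenedioxy)hexan-5-yl 14-methylpentadecanoate F6. Acetonide hydrolysis (TFA/H2O 9:1, 0 °C) then gives 17.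

## Further compounds

F1 | step 6 | 2,6-dideoxy-3,4-O-isopropylidene-L-lyxo-hexopyranose (anomeric mixture) | C[C@@H]1OC(O)C[C@@H]2OC(C)(C)O[C@H]12
F2 | step 6 | (2S,3R,4R)-5-iodo-3,4-(isopropylidenedioxy)pentan-2-yl formate | O=CO[C@@H](C)[C@H]1OC(C)(C)O[C@H]1CI
F3 | step 8 | (1Z,3S,4R,5S)-1-(BisOx)-1-(tert-butyldimethylsilyloxy)-3,4-(isopropylidenedioxy)hex-1-en-5-yl formate | O=CO[C@@H](C)[C@H]1OC(C)(C)O[C@H]1/C=C(\O[Si](C)(C)C(C)(C)C)c2coc(Cc3cnco3)n2
F4 | step 8 | (1Z,3S,4R,5S)-1-(BisOx)-1-(tert-butyldimethylsilyloxy)-3,4-(isopropylidenedioxy)hex-1-en-5-ol | O[C@@H](C)[C@H]1OC(C)(C)O[C@H]1/C=C(\O[Si](C)(C)C(C)(C)C)c2coc(Cc3cnco3)n2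
F5 | step 8 | (1Z,3S,4R,5S)-1-(BisOx)-1-(tert-butyldimethylsilyloxy)-3,4-(isopropylidenedioxy)hex-1-en-5-yl 14-methylpentadecanoate | CC(C)CCCCCCCCCCCCC(=O)O[C@@H](C)[C@H]1OC(C)(C)O[C@H]1/C=C(\O[Si](C)(C)C(C)(C)C)c2coc(Cc3cnco3)n2
F6 | step 10 | (1R,3S,4R,5S)-1-(BisOx)-1-hydroxy-3,4-(isopropylidenedioxy)hexan-5-yl 14-methylpentadecanoate | CC(C)CCCCCCCCCCCCC(=O)O[C@@H](C)[C@H]1OC(C)(C)O[C@H]1C[C@@H](O)c2coc(Cc3cnco3)n2
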